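**Plan**

- Ring numbering as in cyclohexan-1-ol: C1 = C(OH)CH3, C2 = CH carrying the pentenyl chain, C3 = quaternary C, C4 = CHBr, C5 and C6 = CH2.
- Retrosynthesis: the 4-hydroxy-4-methylpent-2-enyl chain is cut at its C=C bond (allyl group plus 2-methylbut-3-en-2-ol); the ring is then cut at C5–C6 and at C2–C3 into two three-carbon units.
- Enabling feature: C4 (CHBr) lies between quaternary C3 and CH2-5 and para to the carbinol C1. C3–C4–C5 can therefore be a 3-chloro-2-bromo-1-triflate (a doubly electrophilic bromonium-ion surrogate), and C6–C1–C2 the 2-methylallyl end of a linalool-derived (E)-allyl metal (doubly nucleophilic, with the C1 oxygen arriving as water).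
- Forward: allylbarium alkylation makes C5–C6; in the same flask HFIP ionises the C3–Cl bond and the 1,5-disposed E-alkene closes the bromonium ion (C2–C3) with hydration at C1; cross-metathesis and desilylation finish.
- Stereochemistry: C3 and C4 come from catalytic enantioselective anti bromochlorination of an E-allylic alcohol (C3 retained by double inversion); C2 and C1 from the E-alkene in a chair transition state; the side-chain carbinol from (S)-linalool; the two E-alkenes from SeO2 oxidation and metathesis.

Key step: step 7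

Assumption: (S)-(+)-linalool of high enantiomeric purity and pent-1-en-4-yne are taken as commercial, and the ligand enantiomer in step 2 is the one that delivers the (2S,3R) bromochloride.

**Step 1**
Reactants: 1 pent-1-en-4-yne
Product: 3 (2E)-3-methylhexa-2,5-dien-1-ol, via alkenylalane 2 (not isolated)
Conditions: Me3Al, Cp2ZrCl2 (cat.), CH2Cl2, 0 → 23 °C; then (CH2O)n, THF, 23 °C; aqueous work-up
Reagents that add atoms: trimethylaluminium, C[Al](C)C; paraformaldehyde (as formaldehyde), C=O
Why: Negishi zirconium-catalysed carboalumination adds Me–Al syn and regioselectively across the terminal alkyne only, so trapping the alkenylalane with formaldehyde should give the E-trisubstituted allylic alcohol with the terminal alkene untouched.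

**Step 2**
Reactants: 3 (2E)-3-methylhexa-2,5-dien-1-ol
Product: 4 (2S,3R)-2-bromo-3-chloro-3-methylhex-5-en-1-ol
Conditions: NBS, ClTi(OiPr)3, chiral tridentate Schiff-base ligand (20 mol %), hexanes, −20 °C
Reagents that add atoms: N-bromosuccinimide, O=C1CCC(=O)N1Br; chlorotitanium triisopropoxide, CC(C)O[Ti](Cl)(OC(C)C)OC(C)C
Why: In this titanium-alkoxide-templated catalytic enantioselective bromochlorination of an allylic alcohol, the chiral titanium complex should deliver Br+ to one face of the E-alkene and chloride anti to the tertiary carbon, setting both stereocentres by catalyst control while the unactivated terminal alkene stays intact.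

**Step 3**
Reactants: 4 (2S,3R)-2-bromo-3-chloro-3-methylhex-5-en-1-ol
Product: 5 (2S,3R)-2-bromo-3-chloro-3-methylhex-5-en-1-yl trifluoromethanesulfonate
Conditions: Tf2O, 2,6-lutidine, CH2Cl2, −78 °C; used without purification
Reagents that add atoms: trifluoromethanesulfonic anhydride, O=S(=O)(OS(=O)(=O)C(F)(F)F)C(F)(F)F
Why: O-Sulfonylation of the primary alcohol at low temperature with a hindered base should give the triflate without epoxide formation or ionisation of the tertiary chloride.

**Step 4**
Reactants: 6 (S)-(+)-linalool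
Product: 7 tert-butyl{[(3S)-3,7-dimethylocta-1,6-dien-3-yl]oxy}dimethylsilane
Conditions: TBSOTf, 2,6-lutidine, CH2Cl2, 0 → 23 °C
Reagents that add atoms: tert-butyldimethylsilyl trifluoromethanesulfonate, CC(C)(C)[Si](C)(C)OS(=O)(=O)C(F)(F)F
Why: Silylation with the silyl triflate protects the tertiary allylic alcohol against the organometallic and ionising conditions to come; the stereocentre is taken unchanged from the chiral pool.

**Step 5**
Reactants: 7 tert-butyl{[(3S)-3,7-dimethylocta-1,6-dien-3-yl]oxy}dimethylsilane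
Product: 8 (2E,6S)-6-[(tert-butyldimethylsilyl)oxy]-2,6-dimethylocta-2,7-dien-1-ol
Conditions: SeO2 (cat.), t-BuOOH, salicylic acid (cat.), CH2Cl2, 23 °C; then NaBH4, MeOH, 0 °C
Reagents that add atoms: tert-butyl hydroperoxide, CC(C)(C)OO
Why: Selenium dioxide allylic oxidation (ene then [2,3]-sigmatropic shift) is selective for the E-methyl group of the trisubstituted alkene, so the (E)-allylic alcohol should result, with borohydride returning any over-oxidised enal.

**Step 6**
Reactants: 8 (2E,6S)-6-[(tert-butyldimethylsilyl)oxy]-2,6-dimethylocta-2,7-dien-1-ol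
Product: 9 tert-butyl{[(3S,6E)-8-chloro-3,7-dimethylocta-1,6-dien-3-yl]oxy}dimethylsilane
Conditions: NCS, Me2S, CH2Cl2, −30 → 0 °C
Reagents that add atoms: N-chlorosuccinimide, O=C1CCC(=O)N1Cl
Why: Corey–Kim chlorination converts the primary allylic alcohol into the chloride by SN2 on the alkoxysulfonium salt, without allylic transposition or loss of the E geometry.

**Step 7**
Reactants: 9 tert-butyl{[(3S,6E)-8-chloro-3,7-dimethylocta-1,6-dien-3-yl]oxy}dimethylsilane; 5 (2S,3R)-2-bromo-3-chloro-3-methylhex-5-en-1-yl trifluoromethanesulfonate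
Product: 12 (1S,2S,3S,4S)-4-bromo-2-{(3S)-3-[(tert-butyldimethylsilyl)oxy]-3-methylpent-4-en-1-yl}-1,3-dimethyl-3-(prop-2-en-1-yl)cyclohexan-1-ol, via allylbarium chloride 10 (not isolated), via bromochloride triene 11 (not isolated)
Conditions: 9, Rieke Ba (BaI2, Li biphenylide), THF, −78 °C; then 5, −78 °C; then THF exchanged for HFIP–H2O (20:1), K2CO3, 23 °C
Reagents that add atoms: water, O
Why: Allylbarium 10, configurationally stable at −78 °C, should displace the primary triflate of 5 at its unsubstituted α-carbon (SN2, C5–C6 bond) to give the (6E)-bromochloride triene 11 with C–Br and C–Cl intact; in HFIP the tertiary chloride then ionises with anchimeric help from the anti bromine to a single-enantiomer bromonium ion, the trisubstituted alkene attacks its tertiary carbon (C2–C3 bond), and water captures the tertiary cation at C1. The closest known reaction types are the α-selective, geometry-retentive alkylation of allylbarium reagents and the solvolytic, enantiospecific bromonium polyene cyclisation of vicinal bromochlorides. The ring closes in the 6-endo mode through a chair transition state. C3 keeps its configuration by double inversion (bromine in, C2 in anti to bromine), C4 is untouched, C2 follows from the E-alkene in the chair (chain equatorial) and C1 from anti, equatorial capture of the cation by water. The step needs α- over γ-alkylation with retention of E geometry (barium at −78 °C), ionisation only after the C–C coupling (non-ionising THF stage first), and cyclisation faster than intermolecular capture of the bromonium ion (intramolecular chair closure, little water).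

**Step 8**
Reactants: 12 (1S,2S,3S,4S)-4-bromo-2-{(3S)-3-[(tert-butyldimethylsilyl)oxy]-3-methylpent-4-en-1-yl}-1,3-dimethyl-3-(prop-2-en-1-yl)cyclohexan-1-ol; 13 2-methylbut-3-en-2-ol
Product: 14 (1S,2S,3S,4S)-4-bromo-2-{(3S)-3-[(tert-butyldimethylsilyl)oxy]-3-methylpent-4-en-1-yl}-3-[(2E)-4-hydroxy-4-methylpent-2-en-1-yl]-1,3-dimethylcyclohexan-1-ol
Conditions: Grubbs II (5 mol %), 13 (10 equiv), CH2Cl2, 40 °C
Reagents that add atoms: none
Why: Olefin cross-metathesis between the terminal allyl group and the tertiary allylic alcohol 13 should give the E-disubstituted alkene, while the vinyl group on the quaternary silyloxy carbon is too hindered to take part.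

**Step 9**
Reactants: 14 (1S,2S,3S,4S)-4-bromo-2-{(3S)-3-[(tert-butyldimethylsilyl)oxy]-3-methylpent-4-en-1-yl}-3-[(2E)-4-hydroxy-4-methylpent-2-en-1-yl]-1,3-dimethylcyclohexan-1-ol
Product: 15 (1S,2S,3S,4S)-4-bromo-2-[(3S)-3-hydroxy-3-methylpent-4-en-1-yl]-3-[(2E)-4-hydroxy-4-methylpent-2-en-1-yl]-1,3-dimethylcyclohexan-1-ol
Conditions: TBAF, THF, 45 °C
Reagents that add atoms: none
Why: Fluoride cleaves the tertiary silyl ether and no stereocentre is touched.

**Compound list**

1 | pent-1-en-4-yne | C=CCC#C | starting material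
2 | dimethyl[(1E)-2-methylpenta-1,4-dien-1-yl]alumane | C=CC/C(C)=C/[Al](C)C | intermediate (not isolated)
3 | (2E)-3-methylhexa-2,5-dien-1-ol | C=CC/C(C)=C/CO | intermediate
4 | (2S,3R)-2-bromo-3-chloro-3-methylhex-5-en-1-ol | OC[C@H](Br)[C@](C)(Cl)CC=C | intermediate
5 | (2S,3R)-2-bromo-3-chloro-3-methylhex-5-en-1-yl trifluoromethanesulfonate | FC(F)(F)S(=O)(=O)OC[C@H](Br)[C@](C)(Cl)CC=C | intermediate
6 | (S)-(+)-linalool, (3S)-3,7-dimethylocta-1,6-dien-3-ol | C=C[C@@](C)(O)CCC=C(C)C | starting material
7 | tert-butyl{[(3S)-3,7-dimethylocta-1,6-dien-3-yl]oxy}dimethylsilane | C=C[C@@](C)(O[Si](C)(C)C(C)(C)C)CCC=C(C)C | intermediate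
8 | (2E,6S)-6-[(tert-butyldimethylsilyl)oxy]-2,6-dimethylocta-2,7-dien-1-ol | C=C[C@@](C)(O[Si](C)(C)C(C)(C)C)CC/C=C(\C)CO | intermediate
9 | tert-butyl{[(3S,6E)-8-chloro-3,7-dimethylocta-1,6-dien-3-yl]oxy}dimethylsilane | C=C[C@@](C)(O[Si](C)(C)C(C)(C)C)CC/C=C(\C)CCl | intermediate
10 | chlorido[(2E,6S)-6-[(tert-butyldimethylsilyl)oxy]-2,6-dimethylocta-2,7-dien-1-yl]barium | C=C[C@@](C)(O[Si](C)(C)C(C)(C)C)CC/C=C(\C)C[Ba]Cl | intermediate (not isolated)
11 | tert-butyl{[(3S,6E,10S,11R)-10-bromo-11-chloro-3,7,11-trimethyltetradeca-1,6,13-trien-3-yl]oxy}dimethylsilane | C=C[C@@](C)(O[Si](C)(C)C(C)(C)C)CC/C=C(\C)CC[C@H](Br)[C@](C)(Cl)CC=C | intermediate (not isolated)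
12 | (1S,2S,3S,4S)-4-bromo-2-{(3S)-3-[(tert-butyldimethylsilyl)oxy]-3-methylpent-4-en-1-yl}-1,3-dimethyl-3-(prop-2-en-1-yl)cyclohexan-1-ol | C=C[C@@](C)(O[Si](C)(C)C(C)(C)C)CC[C@H]1[C@](C)(CC=C)[C@@H](Br)CC[C@]1(C)O | intermediate
13 | 2-methylbut-3-en-2-ol | C=CC(C)(C)O | starting material
14 | (1S,2S,3S,4S)-4-bromo-2-{(3S)-3-[(tert-butyldimethylsilyl)oxy]-3-methylpent-4-en-1-yl}-3-[(2E)-4-hydroxy-4-methylpent-2-en-1-yl]-1,3-dimethylcyclohexan-1-ol | C=C[C@@](C)(O[Si](C)(C)C(C)(C)C)CC[C@H]1[C@](C)(C/C=C/C(C)(C)O)[C@@H](Br)CC[C@]1(C)O | intermediate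
15 | (1S,2S,3S,4S)-4-bromo-2-[(3S)-3-hydroxy-3-methylpent-4-en-1-yl]-3-[(2E)-4-hydroxy-4-methylpent-2-en-1-yl]-1,3-dimethylcyclohexan-1-ol | C=C[C@@](C)(O)CC[C@H]1[C@](C)(C/C=C/C(C)(C)O)[C@@H](Br)CC[C@]1(C)O | target

**Totals**

Total step count: 9. Longest linear sequence: 6 steps (steps 4, 5, 6, 7, 8, 9).

**Steps most likely to fail**

Step 7. In the first stage the allylbarium may act as a base or attack bromine (elimination of the β-bromo triflate) or lose its E geometry. In the second stage the ring cation may lose a proton or be trapped by the silyl ether oxygen instead of by water. The fallback sets out from 9 and 3 and comes back at 12. It gives up the preformed bromochloride and uses a halogen-free polyene with an external bromonium source. Compound 9 is converted with sodium benzenesulfinate into the allylic sulfone tert-butyl{[(3S,6E)-3,7-dimethyl-8-(phenylsulfonyl)octa-1,6-dien-3-yl]oxy}dimethylsilane F1, and 3 with PBr3 into (2E)-1-bromo-3-methylhexa-2,5-diene F2. Lithiated F1 is alkylated with F2 to the coupled sulfone F3 (C8 epimers). Palladium-catalysed hydride desulfonylation then gives the tetraene tert-butyl{[(3S,6E,10E)-3,7,11-trimethyltetradeca-1,6,10,13-tetraen-3-yl]oxy}dimethylsilane F4. Bromonium-induced cyclisation of F4 with an electrophilic bromine reagent in a wet ionising solvent should give 12 together with its ring-enantiomeric (1R,2R,3R,4R) diastereomer F5. The two are diastereomers because of the (S)-carbinol and are separated by chromatography.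

Step 2. Halogen delivery may proceed with insufficient enantio- or regiocontrol on this skipped-diene allylic alcohol. The fallback sets out from 3 and comes back at 4. The ligand-free titanium-mediated bromochlorination gives 4 as a racemate with its enantiomer (2R,3S)-2-bromo-3-chloro-3-methylhex-5-en-1-ol F6. Compound 4 is then obtained by resolution on a chiral stationary phase or by lipase-catalysed acylation, in place of asymmetric catalysis.

Step 8. Ring-closing metathesis onto the vinyl group, homodimerisation, or slow reaction of the allyl group next to the quaternary carbon may compete. The fallback sets out from 12 and comes back at 14, building the chain by carbonyl chemistry. Osmium-catalysed dihydroxylation with periodate cleavage of the less hindered allyl alkene gives the aldehyde F7 (12 with CH2CHO in place of the allyl group). Horner–Wadsworth–Emmons reaction with triethyl phosphonoacetate gives the (E)-enoate F8 (12 with (E)-CH2CH=CHCO2Et in place of the allyl group). Double 1,2-addition of MeMgBr/CeCl3 to the ester then gives 14.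

**Further compounds**

F1 | step 7 | tert-butyl{[(3S,6E)-3,7-dimethyl-8-(phenylsulfonyl)octa-1,6-dien-3-yl]oxy}dimethylsilane | C=C[C@@](C)(O[Si](C)(C)C(C)(C)C)CC/C=C(\C)CS(=O)(=O)c1ccccc1
F2 | step 7 | (2E)-1-bromo-3-methylhexa-2,5-diene | C=CC/C(C)=C/CBr
F3 | step 7 | tert-butyl{[(3S,6E,10E)-3,7,11-trimethyl-8-(phenylsulfonyl)tetradeca-1,6,10,13-tetraen-3-yl]oxy}dimethylsilane (C8 epimers) | C=C[C@@](C)(O[Si](C)(C)C(C)(C)C)CC/C=C(\C)C(C/C=C(\C)CC=C)S(=O)(=O)c1ccccc1
F4 | step 7 | tert-butyl{[(3S,6E,10E)-3,7,11-trimethyltetradeca-1,6,10,13-tetraen-3-yl]oxy}dimethylsilane | C=C[C@@](C)(O[Si](C)(C)C(C)(C)C)CC/C=C(\C)CC/C=C(\C)CC=C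
F5 | step 7 | (1R,2R,3R,4R)-4-bromo-2-{(3S)-3-[(tert-butyldimethylsilyl)oxy]-3-methylpent-4-en-1-yl}-1,3-dimethyl-3-(prop-2-en-1-yl)cyclohexan-1-ol | C=C[C@@](C)(O[Si](C)(C)C(C)(C)C)CC[C@@H]1[C@@](C)(CC=C)[C@H](Br)CC[C@@]1(C)O
F6 | step 2 | (2R,3S)-2-bromo-3-chloro-3-methylhex-5-en-1-ol | OC[C@@H](Br)[C@@](C)(Cl)CC=C
F7 | step 8 | aldehyde, 12 with CH2CHO in place of the allyl group | C=C[C@@](C)(O[Si](C)(C)C(C)(C)C)CC[C@H]1[C@](C)(CC=O)[C@@H](Br)CC[C@]1(C)O
F8 | step 8 | (E)-enoate, 12 with (E)-CH2CH=CHCO2Et in place of the allyl group | C=C[C@@](C)(O[Si](C)(C)C(C)(C)C)CC[C@H]1[C@](C)(C/C=C/C(=O)OCC)[C@@H](Br)CC[C@]1(C)O
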